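## Structural features

The target is the 2‑hydroxybenzoate of a daucane diol. A cyclopentane (ring A: C1, C2, C3, C4, C5) is fused through C1–C5 to a cycloheptene (ring B: C1, C5, C6, C7, C8, C9, C10) whose C8–C9 alkene carries the C14 methyl group. Four stereocentres are contiguous: quaternary C1 (angular methyl C15), C5 (ring‑fusion hydrogen), C4 (tertiary alcohol and isopropyl group) and C6 (ester oxygen). The methyl group and the C4 hydroxyl lie on one face, H5 and the C6 oxygen on the other, so the ring fusion is trans. Three features are fragile. The tertiary hydroxyl is β to C6, so any C6 ketone can dehydrate or undergo retro‑aldol cleavage. The C8–C9 alkene is β,γ to C6 and moves into conjugation through C7 under base. The salicylate has a free phenol. The real difficulty is quaternary C1 and its neighbour C5: a methyl group must be placed on a fully substituted carbon on a defined face, and H5 must then end up trans to it. The key step uses the C1–C5 bond as a tetrasubstituted alkene: the C4 hydroxyl and a cis C6 hydroxyl are both allylic to it and mark the face the methyl group needs, and C1 is β to C6, so a methylene added across C1–C5 can later be cut at C5–C15 through a C6 ketone. Because of the fragile features, C5 cannot be corrected by base afterwards; the protonation that sets it is the weak point of the plan.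

## Logic of the disconnections

24 is cut at the ester C–O bond to 21 and 22. The acyl group goes on last so that the phenol and the ester see no redox chemistry. The gain is a plain diol; the demand is acylation of the secondary hydroxyl next to a free tertiary one, without a phenol protecting group.

21 is cut at the C6–H bond to 19. A C6 ketone lets the C4 hydroxyl deliver hydride to its own face, which places the C6 oxygen trans to it. The gain is one stereocentre fewer and a carbonyl at C6; the demand is a reduction free of base.

19 is cut at C5–H and C15–H, with C5–C15 re‑formed, to 17. The angular methyl is read as the methylene of a cyclopropane conjugated to the C6 carbonyl. The gain is that the quaternary methyl and the ring‑fusion hydrogen both come from one three‑membered ring. The demand is cleavage of the exocyclic cyclopropane bond only, and protonation of C5 on the face opposite the methyl group.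

17 is taken back to 16 by an oxidation‑level change at C6, because the free C6 carbinol is wanted as a second directing group in the step before.

16 is cut at C1–C15 and C5–C15 to 13 and 14. This is the strategic cut: two stereocentres, one quaternary, collapse to a flat tetrasubstituted alkene flanked by two hydroxyls on the face where the methylene must arrive. The demand is face selectivity and selectivity for C1–C5 over C8–C9.

13 is taken back to 12 (protecting group) and 12 is cut at C8–C9 to 11. A ring‑closing metathesis retron places the trisubstituted alkene without ambiguity. The gain is an open ring B with two alkene arms held cis on ring A; the demand is seven‑ring closure onto a 1,1‑disubstituted alkene.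

11 is cut at C6–C7 to 9 and 10. The gain is an aldehyde at C6; the demand is addition to the aldehyde face that leaves the C6 hydroxyl cis to the C4 oxygen after ring closure.

9 is cut at C9–C10 to 7 and 8, and 7 is taken back through 6 to 5. C10 becomes the methyl group of a simple enal; the demand is functionalisation of that methyl group and not of the ring methylene C2.

5 is cut at C1–C5 to 4, and 4 is reconnected between its two carbonyl carbons to 2 and then 1. The gain is that ring A and the C4 stereocentre come from a commercial cyclohexenol. The demand is the aldol mode in which the aldehyde α‑carbon attacks the ketone, with the tertiary oxygen masked.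

## Other disconnections considered

Alternative 1: Ring B is cut at C6–C7 and C9–C10. Forward, the exocyclic silyl dienol ether 6 of the chosen route would trap the parent oxyallyl cation released from 1,3‑dibromopropan‑2‑one A3 by zinc–copper couple in a (4+3) cycloaddition. This closes ring B as the C8 ketone A1 with the C1–C5 alkene in place.
- In its favour: one step takes 6 to the bicycle, no tin is used, and the ketone would reach 13 in three more steps (C8 enol triflate, methyl coupling, desilylation). That is one step fewer than bromination, Stille coupling, allylation, metathesis and desilylation, so on step economy it is the better plan. On the source of C4 and on the need for 6 it is the equal.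
- Against it here: the unsubstituted oxyallyl cation is the least stabilised of its family and is normally made from polyhalogenated ketones with a later dehalogenation, so A3 with the couple alone is a weak point. With a nucleophilic dienol ether the process is probably stepwise and can stop after the first bond. The C8 ketone must then be enolised towards C9 and not C7.
- A structural correction: A1 drawn with the C6 silyloxy group trans to the C4 oxygen is not what the facial model used here predicts. Closure anti to the isopropyl group would give the C6 epimer A2, and only A2 leads to the cis diol that the directed cyclopropanation needs.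
- Comparison: the cycloaddition solves ring B only. The angular methyl would still come from the same cyclopropanation, so this is a shorter but less controlled way to 13, not a different answer to C1. The metathesis was preferred because it fixes the C8–C9 alkene by construction.

Alternative 2: The bicycle is cut at C1–C5 and C9–C10. Forward, the acetoxypyranone A4 with Et3N would give a 3‑oxidopyrylium ylide that adds across its tethered 1,1‑disubstituted alkene in an intramolecular (5+2) cycloaddition. The product is the oxygen‑bridged ketone A5, with rings A and B and quaternary C1 formed together.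
- In its favour: the methyl group is already on C1, so no cyclopropane and no later C–C cleavage are needed. After reductive cleavage of the C5–O bond next to the ketone (for example with SmI2), the freed C9 hydroxyl would lie on the face from which C5 must be protonated. On the ring‑fusion hydrogen this plan is therefore better placed than the chosen one. The C9 allylic alcohol would also allow a reductive allylic transposition that puts the alkene at C8–C9.
- Against it here: face selection in the cycloaddition rests on the fully substituted C4 next to the pyrylium carbon, with a silyl ether and an isopropyl group of similar size on the two faces. A4 needs the tertiary carbinol on an open chain, which costs several steps. Bridge opening, removal of the C9 oxygen and C6 reduction follow the key step.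
- Comparison: the mechanism is well precedented for three‑atom tethers and the bond construction is more convergent. The length is probably similar, and the face selectivity is less predictable than that of a hydroxyl‑bound carbenoid.

Alternative 3: Ring A is cut at C4–C5. Forward, Rh2(OAc)4 would turn the diazo ketone A6 into a carbenoid at C5 that inserts into the tertiary C4–H bond α to the silyloxy group, closing ring A as A7.
- In its favour: C4 would be carried over with retention from a secondary silyl ether that is easy to obtain as one enantiomer. Five‑ring formation by insertion next to oxygen is the preferred mode. A7 is the O‑silyl form of 19, so the last steps are the same; on the endgame it is the equal, and it needs no directing hydroxyl.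
- Against it here: quaternary C1 must be made enantioselectively on a cycloheptenone before the key step, so the central difficulty is moved and not removed. Diazo transfer is next to a quaternary carbon. The carbenoid has other outlets: a 1,2‑shift from C1, insertion into the isopropyl methine, and addition to the C8–C9 alkene. The ring fusion formed by insertion may be cis, and equilibration at C5 would then be needed in a β‑silyloxy ketone that can eliminate.
- Comparison: on C5 it is no better than the chosen plan, and on step count it is comparable.

Key step: step 10

Assumption: 1 is used as the single (S) enantiomer; commercial material that is only enantioenriched would be brought to full purity first (for example through a crystalline ester).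

## Route

Step 1
Reactants: 1 (S)‑terpinen‑4‑ol
Product: 2 (S)‑triethyl{[4‑methyl‑1‑(propan‑2‑yl)cyclohex‑3‑en‑1‑yl]oxy}silane
Conditions: Et3SiOTf, 2,6‑lutidine, CH2Cl2, 0 °C
Reagents that add atoms: triethylsilyl trifluoromethanesulfonate, CC[Si](CC)(CC)OS(=O)(=O)C(F)(F)F
Why: Silylation of a tertiary alcohol with a silyl triflate; the ether masks the oxygen that will be β to the aldehyde in 4, so dehydration and retro‑aldol cleavage are blocked in steps 2 to 8. The C4 stereocentre is not touched.

Step 2
Reactants: 2
Product: 4 (S)‑6‑oxo‑3‑(propan‑2‑yl)‑3‑(triethylsilyloxy)heptanal, via ozonide 3 (not isolated)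
Conditions: O3, CH2Cl2, −78 °C; then PPh3, −78 °C → rt
Reagents that add atoms: ozone, [O-][O+]=O
Why: Ozonolysis of the only alkene (Criegee sequence) with reductive work‑up gives the methyl ketone (C1, C10) and the aldehyde (C6); the stereocentre is remote from the reacting carbons.

Step 3
Reactants: 4
Product: 5 (R)‑2‑methyl‑5‑(propan‑2‑yl)‑5‑(triethylsilyloxy)cyclopent‑1‑ene‑1‑carbaldehyde
Conditions: piperidine (0.2 equiv), AcOH (0.2 equiv), toluene, 60 °C
Reagents that add atoms: none
Why: Amine‑catalysed intramolecular aldol condensation: the enamine of the aldehyde attacks the ketone (five‑ring closure C5–C1) and water is lost to give the tetrasubstituted enal. This is the mode known for 6‑oxoheptanals under amine catalysis, whereas hydroxide gives the acetylcyclopentene. The silyl ether keeps the β‑oxygen from leaving.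

Step 4
Reactants: 5
Product: 6 (R,Z)‑tert‑butyldimethyl{[5‑methylidene‑2‑(propan‑2‑yl)‑2‑(triethylsilyloxy)cyclopentylidene]methoxy}silane
Conditions: t‑BuMe2SiOTf, Et3N, CH2Cl2, 0 °C
Reagents that add atoms: tert‑butyldimethylsilyl trifluoromethanesulfonate, CC(C)(C)[Si](C)(C)OS(=O)(=O)C(F)(F)F
Why: Soft enolisation of an enal: O‑silylation followed by γ‑deprotonation of the methyl group (three unhindered hydrogens, cis to the formyl group) gives the exocyclic silyl dienol ether. Silylation of the s‑trans enal places the silyloxy group on the C4 side of the C5–C6 double bond.

Step 5
Reactants: 6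
Product: 7 (R)‑2‑(bromomethyl)‑5‑(propan‑2‑yl)‑5‑(triethylsilyloxy)cyclopent‑1‑ene‑1‑carbaldehyde
Conditions: N‑bromosuccinimide, THF, −78 → 0 °C
Reagents that add atoms: N‑bromosuccinimide, O=C1CCC(=O)N1Br
Why: Vinylogous bromination of a silyl dienol ether: bromine enters at the γ‑terminus C10 and the conjugated enal is regenerated. Attack at fully substituted C5 is disfavoured and would give the allylic isomer, which converges in step 6.

Step 6
Reactants: 7; 8 tributyl(vinyl)stannane
Product: 9 (R)‑2‑(prop‑2‑en‑1‑yl)‑5‑(propan‑2‑yl)‑5‑(triethylsilyloxy)cyclopent‑1‑ene‑1‑carbaldehyde
Conditions: Pd2(dba)3 (2.5 mol%), AsPh3 (10 mol%), THF, 50 °C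
Reagents that add atoms: tributyl(vinyl)stannane 8, C=C[Sn](CCCC)(CCCC)CCCC
Why: Stille coupling of an allylic bromide through an η3‑allylpalladium intermediate; the vinyl group is transferred to the unsubstituted terminus C10, which restores conjugation of the enal. The conditions are neutral, so the doubly allylic C10 hydrogens are not removed.

Step 7
Reactants: 9; 10 3‑bromo‑2‑methylprop‑1‑ene
Product: 11 (R)‑3‑methyl‑1‑[(R)‑2‑(prop‑2‑en‑1‑yl)‑5‑(propan‑2‑yl)‑5‑(triethylsilyloxy)cyclopent‑1‑en‑1‑yl]but‑3‑en‑1‑ol
Conditions: Zn dust, THF/sat. aq. NH4Cl, 0 °C → rt
Reagents that add atoms: 3‑bromo‑2‑methylprop‑1‑ene 10, CC(=C)CBr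
Why: Barbier‑type 1,2‑allylation of the aldehyde by an allylzinc reagent formed in the flask; the medium is not basic, so C10 is not deprotonated. C6 is set by the C4 centre: the enal reacts with its oxygen on the C4 side, allylic strain turns the isopropyl group perpendicular to the enal plane, and the reagent adds from the other face, that of the C4 oxygen. After ring closure this places the C6 hydroxyl cis to the C4 oxygen.

Step 8
Reactants: 11
Product: 12 C4 triethylsilyl ether of 13 (bicyclic diene with C1–C5 and C8–C9 alkenes, free C6 hydroxyl cis to the C4 oxygen)
Conditions: second‑generation Grubbs catalyst RuCl2(=CHPh)(H2IMes)(PCy3) (5 mol%), CH2Cl2, 40 °C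
Reagents that add atoms: none
Why: Ring‑closing metathesis between the allyl and the 2‑methylallyl arms, held cis on the cyclopentene, closes the seven‑membered ring and forms the trisubstituted C8–C9 alkene with the methyl group on C8 by construction. The tetrasubstituted C1–C5 alkene does not take part.

Step 9
Reactants: 12
Product: 13 (4R,6R)‑dauca‑1(5),8‑diene‑4,6‑diol (ring numbering as above; bicyclic diene diol without C15, C4 and C6 hydroxyls cis)
Conditions: Bu4NF, THF, 50 °C
Reagents that add atoms: none
Why: Fluoride cleavage of the tertiary triethylsilyl ether frees the C4 hydroxyl that must direct the next step; no stereocentre is involved.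

Step 10
Reactants: 13; 14 diiodomethane
Product: 16 cyclopropane‑fused diol (C15 bridges C1 and C5 on the face of the C4 and C6 hydroxyls; C8–C9 alkene intact), via zinc alkoxide 15 (not isolated)
Conditions: Et2Zn (4 equiv), CH2I2 (4 equiv), CH2Cl2, −20 → 0 °C; aq. NH4Cl
Reagents that add atoms: diiodomethane 14, ICI
Why: Et2Zn first turns both hydroxyls into ethylzinc alkoxides (15) and, with CH2I2, forms the iodomethylzinc carbenoid (Furukawa form of the Simmons–Smith reaction). The carbenoid held at the C4 and C6 oxygens transfers CH2 to the C1–C5 alkene in one concerted, stereospecific syn addition through a butterfly‑type transition state; the closest known reaction type is the hydroxyl‑directed cyclopropanation of cyclic allylic alcohols. The three‑membered ring (C1, C5, C15) is closed by this single [2+1] methylene transfer, with C1–C15 and C5–C15 formed together on one face and no stepwise closure. The new stereocentres C1 and C5 are controlled by the C4 stereocentre: its oxygen and the cis C6 oxygen carry the zinc on one face, so C15 arrives there, which is the face of the future angular methyl. The opposite face is in addition shielded by the isopropyl group. Site selectivity is needed as well: C1–C5 is allylic to both alkoxides and is the more electron‑rich alkene, whereas C8–C9 is only homoallylic to the C6 oxygen, so a limited amount of carbenoid should leave it untouched. The excess of Et2Zn converts ZnI2 into the less Lewis acidic EtZnI and so protects the bis‑allylic diol from ionisation.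

Step 11
Reactants: 16
Product: 17 cyclopropyl ketone (C6 ketone of 16, C4 hydroxyl free)
Conditions: Dess–Martin periodinane, NaHCO3, CH2Cl2, 0 °C
Reagents that add atoms: none
Why: Buffered Dess–Martin oxidation of the secondary cyclopropylcarbinol; the tertiary alcohol is inert and no cation or base is generated. In 17, C5 has no hydrogen, so the β‑hydroxy ketone cannot dehydrate.

Step 12
Reactants: 17
Product: 19 trans‑fused hydroxy ketone (4‑hydroxydauc‑8‑en‑6‑one: angular methyl and C4 hydroxyl cis, H5 trans to both), via dilithium enolate alkoxide 18 (not isolated)
Conditions: Li (6 equiv), NH3(l)/THF, −78 °C; isoprene; solid NH4Cl, −78 °C → rt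
Reagents that add atoms: none
Why: Dissolving‑metal cleavage of a cyclopropyl ketone: the ketyl opens the exocyclic C5–C15 bond, which is aligned with the carbonyl π system (C5–C1 lies in the ring plane). The primary carbanion is protonated to the C15 methyl group, and C5–C6 is left as a lithium enolate beside the C4 lithium alkoxide, a dianion that cannot dehydrate, cleave by retro‑aldol or move the C8–C9 alkene. C5 becomes a stereocentre only in the buffered cold quench: protonation on the face opposite the C4 oxygen gives 19, in which C6 stays on the oxygen face (chelate, then hydrogen bond) and away from the isopropyl group. This facial choice is the least secure element of the route and is taken up below.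

Step 13
Reactants: 19
Product: 21 trans‑fused dauc‑8‑ene‑4,6‑diol (C6 hydroxyl trans to the C4 hydroxyl and to the angular methyl), via boron‑bound hydride 20 (not isolated)
Conditions: Me4NBH(OAc)3, AcOH/MeCN, −30 °C
Reagents that add atoms: none
Why: Evans–Saksena reduction of a β‑hydroxy ketone: the tertiary C4 hydroxyl exchanges onto boron and the bound hydride is delivered inside the molecule to C6 on the face of the C4 oxygen. The new hydroxyl therefore ends on the other face, as in the target. The medium is acidic, so the β‑hydroxy ketone and the β,γ‑alkene are safe.

Step 14
Reactants: 21; 22 2,2‑dimethyl‑4H‑1,3‑benzodioxin‑4‑one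
Product: 24 CNP0379621.1, via sodium phenoxide 23 (not isolated)
Conditions: NaN(SiMe3)2 (1.05 equiv), THF, 0 °C; then 22, 0 °C → rt; aq. NH4Cl
Reagents that add atoms: 2,2‑dimethyl‑4H‑1,3‑benzodioxin‑4‑one 22, CC1(C)OC(=O)c2ccccc2O1
Why: Alkoxide opening of a salicylic acid acetonide: the secondary C6 alkoxide adds to the carbonyl and the departing hemiketal alkoxide collapses to acetone and the phenoxide, so the salicylate forms without phenol protection. The tertiary C4 alkoxide is too hindered to compete, and no stereocentre is touched.

## Compound list

1 | (S)‑terpinen‑4‑ol | CC1=CC[C@](O)(C(C)C)CC1 | starting material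
2 | (S)‑triethyl{[4‑methyl‑1‑(propan‑2‑yl)cyclohex‑3‑en‑1‑yl]oxy}silane | CC1=CC[C@](O[Si](CC)(CC)CC)(C(C)C)CC1 | intermediate
3 | secondary ozonide of 2 (1,2,4‑trioxolane across the former alkene; the two ozonide carbons unassigned) | CC12CC[C@@](O[Si](CC)(CC)CC)(C(C)C)CC(OO1)O2 | intermediate
4 | (S)‑6‑oxo‑3‑(propan‑2‑yl)‑3‑(triethylsilyloxy)heptanal | O=CC[C@](O[Si](CC)(CC)CC)(C(C)C)CCC(C)=O | intermediate
5 | (R)‑2‑methyl‑5‑(propan‑2‑yl)‑5‑(triethylsilyloxy)cyclopent‑1‑ene‑1‑carbaldehyde | CC1=C(C=O)[C@](O[Si](CC)(CC)CC)(C(C)C)CC1 | intermediate
6 | (R,Z)‑tert‑butyldimethyl{[5‑methylidene‑2‑(propan‑2‑yl)‑2‑(triethylsilyloxy)cyclopentylidene]methoxy}silane | C=C1CC[C@@](O[Si](CC)(CC)CC)(C(C)C)/C1=C\O[Si](C)(C)C(C)(C)C | intermediate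
7 | (R)‑2‑(bromomethyl)‑5‑(propan‑2‑yl)‑5‑(triethylsilyloxy)cyclopent‑1‑ene‑1‑carbaldehyde | BrCC1=C(C=O)[C@](O[Si](CC)(CC)CC)(C(C)C)CC1 | intermediate
8 | tributyl(vinyl)stannane | C=C[Sn](CCCC)(CCCC)CCCC | starting material
9 | (R)‑2‑(prop‑2‑en‑1‑yl)‑5‑(propan‑2‑yl)‑5‑(triethylsilyloxy)cyclopent‑1‑ene‑1‑carbaldehyde | C=CCC1=C(C=O)[C@](O[Si](CC)(CC)CC)(C(C)C)CC1 | intermediate
10 | 3‑bromo‑2‑methylprop‑1‑ene | CC(=C)CBr | starting material
11 | (R)‑3‑methyl‑1‑[(R)‑2‑(prop‑2‑en‑1‑yl)‑5‑(propan‑2‑yl)‑5‑(triethylsilyloxy)cyclopent‑1‑en‑1‑yl]but‑3‑en‑1‑ol | C=CCC1=C([C@H](O)CC(C)=C)[C@](O[Si](CC)(CC)CC)(C(C)C)CC1 | intermediate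
12 | C4 triethylsilyl ether of 13 (free C6 hydroxyl cis to the C4 oxygen) | CC1=CCC2=C([C@H](O)C1)[C@](O[Si](CC)(CC)CC)(C(C)C)CC2 | intermediate
13 | (4R,6R)‑dauca‑1(5),8‑diene‑4,6‑diol (bicyclic diene diol without C15, hydroxyls cis) | CC1=CCC2=C([C@H](O)C1)[C@](O)(C(C)C)CC2 | intermediate
14 | diiodomethane | ICI | starting material
15 | bis(ethylzinc) alkoxide of 13 | CC1=CCC2=C([C@H](O[Zn]CC)C1)[C@](O[Zn]CC)(C(C)C)CC2 | intermediate
16 | cyclopropane‑fused diol (C15 bridging C1 and C5 on the hydroxyl face) | CC1=CC[C@]23C[C@@]2([C@H](O)C1)[C@](O)(C(C)C)CC3 | intermediate
17 | cyclopropyl ketone (C6 ketone of 16) | CC1=CC[C@]23C[C@@]2(C(=O)C1)[C@](O)(C(C)C)CC3 | intermediate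
18 | dilithium C5–C6 enolate and C4 alkoxide | CC1=CC[C@@]2(C)CC[C@@](O[Li])(C(C)C)C2=C(O[Li])C1 | intermediate
19 | trans‑fused 4‑hydroxydauc‑8‑en‑6‑one (methyl and C4 hydroxyl cis, H5 trans to both) | CC1=CC[C@@]2(C)CC[C@@](O)(C(C)C)[C@@H]2C(=O)C1 | intermediate
20 | tetramethylammonium C4‑alkoxy(diacetoxy)borohydride of 19 | CC1=CC[C@@]2(C)CC[C@@](O[BH-](OC(C)=O)OC(C)=O)(C(C)C)[C@@H]2C(=O)C1.C[N+](C)(C)C | intermediate
21 | trans‑fused dauc‑8‑ene‑4,6‑diol (C6 hydroxyl trans to the C4 hydroxyl) | CC1=CC[C@@]2(C)CC[C@@](O)(C(C)C)[C@@H]2[C@@H](O)C1 | intermediate
22 | 2,2‑dimethyl‑4H‑1,3‑benzodioxin‑4‑one | CC1(C)OC(=O)c2ccccc2O1 | starting material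
23 | sodium phenoxide of 24 | CC1=CC[C@@]2(C)CC[C@@](O)(C(C)C)[C@@H]2[C@@H](OC(=O)c2ccccc2[O-])C1.[Na+] | intermediate
24 | CNP0379621.1 | CC1=CC[C@@]2(C)CC[C@@](O)(C(C)C)[C@@H]2[C@@H](OC(=O)c2ccccc2O)C1 | target

## Step count and least certain steps

Total: 14 steps. Longest linear sequence: 14 steps from 1; compounds 8, 10, 14 and 22 are used as bought.

Step 10 (key step). What may go wrong is loss of site selectivity and ionisation of the substrate. The C6 zinc alkoxide is homoallylic to the C8–C9 alkene and can pass a second methylene to it, and the zinc iodide formed is a Lewis acid towards a diol that is allylic at both carbinol carbons. The fallback changes the carbenoid, not the handling of the zinc reagent. 13 would be treated with a samarium carbenoid (Sm, catalytic HgCl2, ClCH2I, THF, −78 °C → rt). This reagent needs a free allylic hydroxyl, leaves isolated and homoallylic alkenes alone, and generates no strong Lewis acid. It would return to the route at 16 with no new compound.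

Step 12. What may go wrong is protonation of the enolate on the wrong face. The isopropyl group on C4 is expected to stand perpendicular to the enolate plane on the face that must receive the proton, so the kinetic preference may be for the hydroxyl face, which would give the cis‑fused C5 epimer. Correction by base is not available: the β‑hydroxy ketone would dehydrate or cleave, and C7 deprotonation would move the C8–C9 alkene into conjugation. The fallback does not set C5 by protonation.
- It sets out from 16, which would be converted at its secondary hydroxyl into the O‑phenyl thionocarbonate F1 (PhOC(S)Cl, pyridine, DMAP).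
- Bu3SnH with AIBN and catalytic (PhSe)2 would generate the C6 cyclopropylcarbinyl radical, which opens the exocyclic C5–C15 bond. Fast hydrogen transfer to the primary radical would give the angular methyl and the C5–C6 alkene F2.
- VO(acac)2 and t‑BuOOH, directed by the C4 hydroxyl, would give the epoxide F3 on the hydroxyl face.
- Cp2TiCl (trivalent titanium, from Cp2TiCl2 and Zn) with 1,4‑cyclohexadiene would open the epoxide to the tertiary C5 radical. This radical should take its hydrogen atom anti to the bulky titanium alkoxide on C6, giving the trans‑fused 6‑epi diol F4.
- Dess–Martin oxidation of F4 would come back to the route at 19, which would then never have met base or acid.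

Step 4. What may go wrong is loss of regiocontrol in the γ‑deprotonation: removal of a ring hydrogen at C2 would give the endocyclic dienol ether, which is useless for steps 5 and 6. The fallback fixes the position of the new alkene before silylation. It sets out from 5. Irradiation at about 350 nm with a weak base (1,2‑dimethylimidazole) would cause photochemical deconjugation: the 1,5‑hydrogen shift can only take a hydrogen from the methyl group cis to the formyl group, and ketonisation of the dienol would give the β,γ‑unsaturated aldehyde F5 with the exocyclic methylene. t‑BuMe2SiOTf and Et3N would then remove the one remaining acidic hydrogen, at C5, and the route is rejoined at 6.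

Step 7. What may go wrong is poor facial selectivity at the aldehyde, since the C4 centre acts across an sp2 carbon. The C6 epimer would later direct the carbenoid to the wrong face. The fallback replaces substrate control by reagent control. It sets out from 9, which would be treated with B‑(2‑methylallyl)diisopinocampheylborane (from the antipode of B‑methoxydiisopinocampheylborane matched to attack on the face of the C4 oxygen, and 2‑methylallylmagnesium chloride) at −78 °C with an ethanolamine work‑up. It would return at 11 with no new compound.

## Further compounds

F0 | step 10 | none | none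
F1 | step 12 | C6 O‑phenyl thionocarbonate of 16 | CC1=CC[C@]23C[C@@]2([C@H](OC(=S)Oc4ccccc4)C1)[C@](O)(C(C)C)CC3
F2 | step 12 | dauca‑5,8‑dien‑4‑ol with the angular methyl in place (C5–C6 alkene, C4 hydroxyl cis to the methyl group) | CC1=CC[C@@]2(C)CC[C@@](O)(C(C)C)C2=CC1
F3 | step 12 | 5,6‑epoxide of F2 on the face of the C4 hydroxyl | CC1=CC[C@@]2(C)CC[C@@](O)(C(C)C)[C@]23O[C@@H]3C1
F4 | step 12 | C6 epimer of 21 (trans‑fused, C6 hydroxyl cis to the C4 hydroxyl) | CC1=CC[C@@]2(C)CC[C@@](O)(C(C)C)[C@@H]2[C@H](O)C1
F5 | step 4 | 2‑methylidene‑5‑(propan‑2‑yl)‑5‑(triethylsilyloxy)cyclopentane‑1‑carbaldehyde (configuration of the formyl‑bearing carbon unassigned) | C=C1CC[C@@](O[Si](CC)(CC)CC)(C(C)C)C1C=O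
F0 | step 7 | none | none
A1 | alternative 1 | (4+3) cycloadduct, C8 ketone with C1–C5 alkene, C6 silyloxy trans to the C4 silyloxy group | O=C1CCC2=C([C@@H](O[Si](C)(C)C(C)(C)C)C1)[C@](O[Si](CC)(CC)CC)(C(C)C)CC2
A2 | alternative 1 | C6 epimer of A1 (C6 silyloxy cis to the C4 silyloxy group) | O=C1CCC2=C([C@H](O[Si](C)(C)C(C)(C)C)C1)[C@](O[Si](CC)(CC)CC)(C(C)C)CC2
A3 | alternative 1 | 1,3‑dibromopropan‑2‑one | BrCC(=O)CBr
A4 | alternative 2 | 6‑acetoxy‑5‑methyl‑2H‑pyran‑3(6H)‑one carrying at C2 the silylated tertiary carbinol with the 3‑methylbut‑3‑enyl tether (ring carbons unassigned) | CC1=CC(=O)C(OC1OC(C)=O)[C@](O[Si](CC)(CC)CC)(C(C)C)CCC(C)=C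
A5 | alternative 2 | oxygen‑bridged (5+2) cycloadduct (C5–O–C9 bridge, C6 ketone, C7–C8 alkene, C4 triethylsilyl ether) | CC1=CC(=O)[C@]23O[C@H]1C[C@@]2(C)CC[C@@]3(O[Si](CC)(CC)CC)C(C)C
A6 | alternative 3 | 2‑diazo cycloheptenone with quaternary C1 and the silyloxy side chain | CC1=CC[C@@](C)(CC[C@@H](O[Si](C)(C)C(C)(C)C)C(C)C)C(=[N+]=[N-])C(=O)C1
A7 | alternative 3 | C4 tert‑butyldimethylsilyl ether of 19 | CC1=CC[C@@]2(C)CC[C@@](O[Si](C)(C)C(C)(C)C)(C(C)C)[C@@H]2C(=O)C1
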